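## Retrosynthetic overview

1. Target ⇐ bicyclic 7-endo-prenyl trione by one radical cycloisomerization: the C3 radical closes 7-exo onto the C7 prenyl group (cycloheptane), then 5-exo onto the C3 prenyl group (cyclopentane), ending by H-atom transfer.
2. Bicyclic trione ⇐ pyran-masked bicyclic aldehyde: the C7 prenyl group comes from the aldehyde; the 2,2-dimethylpyran is the latent C3-prenyl 1,3-dione.
3. Pyran-masked aldehyde ⇐ chromene + C6 enal acetate by one enantioselective alkylative dearomatization/Michael annulation, which forms the carbocyclic six-ring and the C5, C1 and C7 stereocentres.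
4. Chromene ⇐ phloroglucinol, benzonitrile, geranyl bromide and 3-methylbut-2-enal; enal acetate ⇐ diethyl isopropylidenemalonate.
5. Ring order: 2H-pyran (temporary) → carbocyclic six-ring of the bicyclo[3.3.1]nonane (dearomatization) → cycloheptane → cyclopentane.

The pseudo-enantiomer of the cinchona catalyst that gives the C5 configuration drawn is used in step 7.

Locants for the bicyclic core: C1 benzoyl bridgehead, C2–C3–C4 dicarbonyl bridge, C5 geranyl bridgehead, C6 CH2, C7 CH, C8 CMe2, C9 bridging ketone. "Endo" at C7 means on the side of the C2–C4 bridge.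

## Route

Step 1
Reactants: 1 phloroglucinol; 2 benzonitrile
Product: 4 2,4,6-trihydroxybenzophenone, via ketimine 3 (not isolated)
Conditions: HCl (g), ZnCl2 (cat.), Et2O, 0 °C to rt; then H2O, 100 °C
Reagents that add atoms: water, O
Why: Hoesch acylation, in which the electron-rich triol attacks the protonated nitrile and the ketiminium salt is hydrolysed to the aryl ketone; no stereocentre is formed.

Step 2
Reactants: 4 2,4,6-trihydroxybenzophenone; 5 geranyl bromide
Product: 6 3-geranyl-2,4,6-trihydroxybenzophenone
Conditions: 5 (0.9 equiv), 10% aq KOH, 0 °C to rt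
Reagents that add atoms: none
Why: C-allylation of the ambident phloroglucinolate (Friedel–Crafts-type C-alkylation, favoured over O-alkylation in water), held at the mono stage by limiting the bromide; the E-olefin is retained and no stereocentre is formed.

Step 3
Reactants: 6 3-geranyl-2,4,6-trihydroxybenzophenone; 7 3-methylbut-2-enal
Product: 8 (8-geranyl-5,7-dihydroxy-2,2-dimethyl-2H-chromen-6-yl)(phenyl)methanone
Conditions: ethylenediammonium diacetate (20 mol %), toluene, 110 °C
Reagents that add atoms: none
Why: Knoevenagel condensation at the only free ring CH followed by oxa-6π electrocyclization of the ortho-quinone methide (chromene annulation), closing on the non-chelated OH para to the benzoyl group; the pyran blocks this ring carbon against alkylation and stores the future C3 prenyl group; no stereocentre is formed.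

Step 4
Reactants: 9 diethyl 2-(propan-2-ylidene)propanedioate
Product: 10 2-(propan-2-ylidene)propane-1,3-diol
Conditions: i-Bu2AlH (4.5 equiv), CH2Cl2, −78 to 0 °C
Reagents that add atoms: none
Why: 1,2-reduction of the conjugated diester by the aluminium hydride gives the bis-allylic diol, the tetrasubstituted olefin being too hindered for conjugate reduction; no stereocentre is formed.

Step 5
Reactants: 10 2-(propan-2-ylidene)propane-1,3-diol
Product: 12 2-(hydroxymethyl)-3-methylbut-2-en-1-yl acetate, via cyclic orthoester 11 (not isolated)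
Conditions: MeC(OMe)3, p-toluenesulfonic acid (cat.), CH2Cl2, rt; then H2O
Reagents that add atoms: trimethyl orthoacetate, COC(C)(OC)OC; water, O
Why: cyclic orthoester formation and mild hydrolysis acylate exactly one hydroxyl of the symmetric diol (orthoester mono-acylation); no stereocentre is formed.

Step 6
Reactants: 12 2-(hydroxymethyl)-3-methylbut-2-en-1-yl acetate
Product: 13 2-formyl-3-methylbut-2-en-1-yl acetate
Conditions: PhI(OAc)2 (1.1 equiv), (2,2,6,6-tetramethylpiperidin-1-yl)oxyl (10 mol %), CH2Cl2, rt
Reagents that add atoms: none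
Why: oxoammonium-catalysed oxidation of the primary allylic alcohol to the enal, whose tetrasubstituted olefin cannot isomerize; no stereocentre is formed.

Step 7
Reactants: 8 (8-geranyl-5,7-dihydroxy-2,2-dimethyl-2H-chromen-6-yl)(phenyl)methanone; 13 2-formyl-3-methylbut-2-en-1-yl acetate
Product: 15 pyran-fused bicyclic aldehyde (C7-formyl endo), via C8-alkylated trienone 14 (not isolated)
Conditions: 13 (1.3 equiv), O-allyl-N-(9-anthracenylmethyl)cinchoninium or -cinchonidinium bromide (10 mol %, pseudo-enantiomer chosen for the configuration of 14), Cs2CO3, toluene–CH2Cl2, −40 °C; then AcOH, −40 to 20 °C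
Reagents that add atoms: none
Why: Proposed new method: in the chiral ammonium phenoxide ion pair the only alkylatable ring carbon is chromene C8 (C4a is locked in the pyran, C6 carries the benzoyl group), so SN2 displacement of acetate from 13 breaks the aromaticity and sets the C5 quaternary centre under enantiofacial control; after buffering with AcOH the 2-benzoyl-1,3-dione enol adds through its benzoyl-bearing carbon to the β,β-dimethyl enal (6-exo-trig Michael, necessarily cis to the new CH2 bridge, which fixes C1), and the aldehyde enol is C-protonated from the convex face so that CHO ends endo at C7; the closest known reaction type is the phase-transfer-catalysed alkylative dearomatization–annulation of 3,5-dialkyl acylphloroglucinols with α-(acetoxymethyl) enals.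

Step 8
Reactants: 15 pyran-fused bicyclic aldehyde; 16 (2-methylprop-1-en-1-yl)magnesium bromide
Product: 18 allylic methyl carbonate, via cerium alkoxide 17 (not isolated)
Conditions: 16 (1.3 equiv), CeCl3, THF, −78 °C; then ClCO2Me, −78 to 0 °C
Reagents that add atoms: methyl chloroformate, COC(=O)Cl
Why: the non-basic organocerium reagent adds 1,2 to the hindered aldehyde in preference to the three flanked ketones and without epimerizing C7, and the alkoxide is acylated in the same flask; the new carbinol centre forms unselectively and is removed in step 9.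

Step 9
Reactants: 18 allylic methyl carbonate
Product: 21 bicyclic 7-endo-prenyl 3-prenyl trione (enol form), via C7-prenyl pyran 19 (not isolated), via oxatriene 20 (not isolated)
Conditions: Pd(PPh3)4 (5 mol %), Bu3SnH (2.5 equiv), THF, 0 to 25 °C; then 65 °C; AcOH
Reagents that add atoms: none
Why: Proposed new method: zerovalent palladium ionizes the allylic carbonate and tin hydride delivers hydride to the less hindered CH terminus of the π-allyl (Tsuji–Trost-type allylic hydrogenolysis, trisubstituted olefin retained, the pyran keeping C3 non-nucleophilic); on warming, the 2H-pyran opens by retro-oxa-6π electrocyclization to the 2-alkylidene-1,3-dione, which undergoes palladium–tin hydride conjugate reduction at the exocyclic CH to unveil the C3-prenyl 1,3-dione, C7 being untouched; the closest known reaction types are the palladium-catalysed hydrostannolysis of allylic esters and the hydride 1,4-reduction of Knoevenagel adducts of 1,3-diones.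

Step 10
Reactants: 21 bicyclic 7-endo-prenyl 3-prenyl trione
Product: 22 CNP0155129.1
Conditions: Mn(OAc)3·2H2O (2.2 equiv), degassed EtOH, 25 to 50 °C
Reagents that add atoms: none
Why: Mn(OAc)3 oxidative radical cyclization: the C3 radical adds 7-exo-trig to the endo C7 prenyl olefin (only the endo face is in reach, which fixes C3); the tertiary radical closes 5-exo-trig onto the C3 prenyl olefin through a chair-like transition state that puts the isopropyl-bearing centre trans to the CH2 bridge; the last tertiary radical takes a hydrogen atom from ethanol; the ring-fusion CH arises from attack on the olefin face that places the CMe2 terminus under the C2 carbonyl, its epimer being the main expected by-product.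

## Compound list

1 | phloroglucinol (benzene-1,3,5-triol) | Oc1cc(O)cc(O)c1 | starting material
2 | benzonitrile | N#Cc1ccccc1 | starting material
3 | (2,4,6-trihydroxyphenyl)(phenyl)methanimine, formed as its hydrochloride | N=C(c1ccccc1)c1c(O)cc(O)cc1O | intermediate
4 | 2,4,6-trihydroxybenzophenone | O=C(c1ccccc1)c1c(O)cc(O)cc1O | intermediate
5 | geranyl bromide, (2E)-1-bromo-3,7-dimethylocta-2,6-diene | CC(C)=CCC/C(C)=C/CBr | starting material
6 | 3-geranyl-2,4,6-trihydroxybenzophenone | CC(C)=CCC/C(C)=C/Cc1c(O)cc(O)c(C(=O)c2ccccc2)c1O | intermediate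
7 | 3-methylbut-2-enal | CC(C)=CC=O | starting material
8 | (8-geranyl-5,7-dihydroxy-2,2-dimethyl-2H-chromen-6-yl)(phenyl)methanone | CC(C)=CCC/C(C)=C/Cc1c(O)c(C(=O)c2ccccc2)c(O)c2C=CC(C)(C)Oc12 | intermediate
9 | diethyl 2-(propan-2-ylidene)propanedioate | CCOC(=O)C(=C(C)C)C(=O)OCC | starting material
10 | 2-(propan-2-ylidene)propane-1,3-diol | CC(C)=C(CO)CO | intermediate
11 | 2-methoxy-2-methyl-5-(propan-2-ylidene)-1,3-dioxane | COC1(C)OCC(=C(C)C)CO1 | intermediate
12 | 2-(hydroxymethyl)-3-methylbut-2-en-1-yl acetate | CC(C)=C(CO)COC(C)=O | intermediate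
13 | 2-formyl-3-methylbut-2-en-1-yl acetate | CC(C)=C(C=O)COC(C)=O | intermediate
14 | 6-benzoyl-8-(2-formyl-3-methylbut-2-en-1-yl)-8-geranyl-5-hydroxy-2,2-dimethyl-2H-chromen-7(8H)-one, C8 configured as C5 of 15 | CC(C)=CCC/C(C)=C/C[C@]1(CC(C=O)=C(C)C)C(=O)C(C(=O)c2ccccc2)=C(O)C3=C1OC(C)(C)C=C3 | intermediate
15 | pyran-fused bicyclic aldehyde: 1-benzoyl-5-geranyl-8,8-dimethyl-2,9-dioxobicyclo[3.3.1]non-3-ene-7-carbaldehyde whose C3=C4–O unit belongs to a fused 2,2-dimethyl-2H-pyran; CHO endo at C7; C1, C5, C7 configured as in the target | CC(C)=CCC/C(C)=C/C[C@@]12C[C@@H](C=O)C(C)(C)[C@](C(=O)c3ccccc3)(C2=O)C(=O)C4=C1OC(C)(C)C=C4 | intermediate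
16 | (2-methylprop-1-en-1-yl)magnesium bromide | CC(C)=C[Mg]Br | starting material
17 | dichlorocerium alkoxide of the C7 1-hydroxy-3-methylbut-2-enyl adduct of 15 (carbinol epimers) | CC(C)=CCC/C(C)=C/C[C@@]12C[C@@H](C(O[Ce](Cl)Cl)C=C(C)C)C(C)(C)[C@](C(=O)c3ccccc3)(C2=O)C(=O)C4=C1OC(C)(C)C=C4 | intermediate
18 | allylic methyl carbonate: as 15 with C7 bearing CH(OCO2Me)CH=CMe2 (endo, carbinol epimers) | CC(C)=CCC/C(C)=C/C[C@@]12C[C@@H](C(OC(=O)OC)C=C(C)C)C(C)(C)[C@](C(=O)c3ccccc3)(C2=O)C(=O)C4=C1OC(C)(C)C=C4 | intermediate
19 | C7-prenyl pyran: as 15 with an endo prenyl group at C7 | CC(C)=CCC/C(C)=C/C[C@@]12C[C@@H](CC=C(C)C)C(C)(C)[C@](C(=O)c3ccccc3)(C2=O)C(=O)C4=C1OC(C)(C)C=C4 | intermediate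
20 | oxatriene: 1-benzoyl-5-geranyl-8,8-dimethyl-3-(3-methylbut-2-enylidene)-7-endo-prenylbicyclo[3.3.1]nonane-2,4,9-trione | CC(C)=CCC/C(C)=C/C[C@@]12C[C@@H](CC=C(C)C)C(C)(C)[C@](C(=O)c3ccccc3)(C2=O)C(=O)C(=CC=C(C)C)C1=O | intermediate
21 | 1-benzoyl-5-geranyl-4-hydroxy-8,8-dimethyl-3,7-diprenylbicyclo[3.3.1]non-3-ene-2,9-dione, C7 prenyl endo; C1, C5, C7 configured as in the target | CC(C)=CCC/C(C)=C/C[C@@]12C[C@@H](CC=C(C)C)C(C)(C)[C@](C(=O)c3ccccc3)(C2=O)C(=O)C(CC=C(C)C)=C1O | intermediate
22 | CNP0155129.1: homoadamantane trione with fused cyclopentane; isopropyl trans to the CH2 bridge on the cyclopentane | CC(C)=CCC/C(C)=C/C[C@@]12C[C@H]3C[C@@H]4C(C)(C)[C@@H](C(C)C)C[C@]4(C1=O)C(=O)[C@@](C(=O)c1ccccc1)(C2=O)C3(C)C | target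

## Step count and risks

Total step count: 10. Longest linear sequence: 7 steps (steps 1, 2, 3, 7, 8, 9, 10, from phloroglucinol).

Steps most likely to fail:

**Step 7.** O-alkylation may compete with C-alkylation. The Michael closure between two quaternary carbons has no aldol trap and may revert. Protonation may give the exo aldehyde, which cannot cyclize later. The fallback sets out from 6 and comes back at 21. Prenyl bromide in aqueous KOH gives 3-geranyl-5-prenyl-2,4,6-trihydroxybenzophenone F1. Annulation of F1 with 13 (the step 7 cinchona catalyst in whichever pseudo-enantiomeric form leads to F2, CsOH·H2O, CH2Cl2, −50 °C) runs through alkylation, Michael addition and aldol closure onto C3, giving the adamantanol F2 with the aldehyde carbon locked endo. The regioisomer alkylated at the prenyl-bearing carbon is expected in similar amount and must be separated. Treating F2 with 16 and CeCl3 at −78 °C causes retro-aldol opening and 1,2-addition, giving the allylic alcohol with free 3-prenyl dione F3. ClCO2Me and pyridine give the bis(methyl carbonate) F4, whose enol carbonate masks C3. Pd(PPh3)4 with Bu3SnH, then K2CO3 in MeOH, gives 21.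

**Step 9.** Hydride may go to the CMe2 terminus of the π-allyl. The pyran may open too early, letting C3 attack the π-allyl, or may not open at all. The fallback sets out from 15 and comes back at 21. Wittig reaction with (methoxymethyl)triphenylphosphonium chloride and KN(SiMe3)2 gives the methyl enol ether F5. Dilute aqueous HCl in THF at 0 °C gives the homologated aldehyde F6. Wittig reaction with isopropyltriphenylphosphonium iodide and n-BuLi gives 19, which is isolated here. Heating 19 in toluene at 80 °C with diethyl 2,6-dimethyl-1,4-dihydropyridine-3,5-dicarboxylate reduces the oxatriene 20 as it forms and gives 21.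

**Step 10.** The final tertiary radical may be oxidized by trivalent manganese instead of taking hydrogen from ethanol, giving olefins or ethers. The face selectivity of the first ring closure is modest. The fallback sets out from 21 and comes back at 22. Mn(OAc)3·2H2O with Cu(OAc)2 in AcOH at 25 °C ends the same cascade by clean oxidative elimination to the isopropenyl cage F7. H2 (1 atm) with RhCl(PPh3)3 in benzene then reduces only the 1,1-disubstituted olefin, leaving the geranyl group intact, and gives 22.

## Further compounds

F1 | step 7 | 3-geranyl-5-prenyl-2,4,6-trihydroxybenzophenone | CC(C)=CCC/C(C)=C/Cc1c(O)c(CC=C(C)C)c(O)c(C(=O)c2ccccc2)c1O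
F2 | step 7 | adamantanol: 1-benzoyl-5-geranyl-3-prenyl-8,8-dimethyl trione with C3 and C7 bridged by CH(OH) | CC(C)=CCC/C(C)=C/C[C@@]12C[C@@H]3C(C)(C)[C@](C(=O)c4ccccc4)(C2=O)C(=O)[C@](CC=C(C)C)(C1=O)C3O
F3 | step 7 | allylic alcohol with free 3-prenyl dione: as 21 with C7 bearing endo CH(OH)CH=CMe2 | CC(C)=CCC/C(C)=C/C[C@@]12C[C@@H](C(O)C=C(C)C)C(C)(C)[C@](C(=O)c3ccccc3)(C2=O)C(=O)C(CC=C(C)C)=C1O
F4 | step 7 | bis(methyl carbonate) of F3 (allylic carbonate and C4 enol carbonate) | CC(C)=CCC/C(C)=C/C[C@@]12C[C@@H](C(OC(=O)OC)C=C(C)C)C(C)(C)[C@](C(=O)c3ccccc3)(C2=O)C(=O)C(CC=C(C)C)=C1OC(=O)OC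
F5 | step 9 | methyl enol ether: as 15 with C7 bearing endo CH=CHOMe | CC(C)=CCC/C(C)=C/C[C@@]12C[C@@H](C=COC)C(C)(C)[C@](C(=O)c3ccccc3)(C2=O)C(=O)C4=C1OC(C)(C)C=C4
F6 | step 9 | homologated aldehyde: as 15 with C7 bearing endo CH2CHO | CC(C)=CCC/C(C)=C/C[C@@]12C[C@@H](CC=O)C(C)(C)[C@](C(=O)c3ccccc3)(C2=O)C(=O)C4=C1OC(C)(C)C=C4
F7 | step 10 | isopropenyl analogue of the target | CC(C)=CCC/C(C)=C/C[C@@]12C[C@H]3C[C@@H]4C(C)(C)[C@@H](C(C)=C)C[C@]4(C1=O)C(=O)[C@@](C(=O)c1ccccc1)(C2=O)C3(C)C
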